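**Strategy.** The cyclohexane ring of the quinic acid core is opened at C1–C6 and C4–C5 (C1 = carbinol carbon bearing CO2H, C4 = succinylated CH, C5 = neighbouring caffeoylated CH), which leaves a C1–C4 diene and a C5–C6 dienophile. The feature used is the O,CO2H-substituted C1: in a 1,4-dioxygenated dienoate it is the nucleophilic terminus. The diene is the cyclic di-tert-butylsilylene bis(enol ether) of tert-butyl 2,5-dioxopentanoate (Z,Z, locked s-cis); one catalytic enantioselective Diels–Alder reaction with methyl vinyl ketone closes the ring and sets C1 and C5. Baeyer–Villiger oxidation gives O5, reductive transposition and dihydroxylation install O3 and O4, and regioselective acylations finish.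

Key step: step 4

Remark on numbering: ring positions are numbered as in quinic acid throughout (C1 carbinol carbon with the carboxyl group; O3 and O4 cis to O1; O5 trans to them and cis to the carboxyl group); "quinate" means the ester of (−)-quinic acid.

Assumption: the sense of asymmetric induction of the (S)-configured catalyst in step 4 is taken from the accepted transition-state model for s-trans enones; if the opposite sense were found, the mirror-image catalyst would be used with nothing else changed.

Step 1
Reactants: 1 di-tert-butyl oxalate; 2 but-3-en-1-ylmagnesium bromide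
Product: 3 tert-butyl 2-oxohex-5-enoate
Conditions: 2 (0.5 M in THF) added to 1 (1.3 equiv), THF, −78 °C; then 1 M HCl, 0 °C
Reagents that add atoms: none
Why: Grignard addition to one ester group of the oxalate gives a magnesium hemiketal that is stable at −78 °C and collapses to the α-keto ester only on quench, so a second addition does not occur (mono-acylation of a Grignard reagent by a dialkyl oxalate).

Step 2
Reactants: 3 tert-butyl 2-oxohex-5-enoate
Product: 4 tert-butyl 2,5-dioxopentanoate
Conditions: O3, CH2Cl2, −78 °C; then Me2S, −78 → 23 °C; used crude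
Reagents that add atoms: ozone, [O-][O+]=O
Why: Ozonolysis with reductive work-up cleaves the only C=C bond to the aldehyde, and the α-keto ester is inert to ozone.

Step 3
Reactants: 4 tert-butyl 2,5-dioxopentanoate
Product: 5 tert-butyl 2,2-di-tert-butyl-1,3,2-dioxasilepine-4-carboxylate (cyclic silylene bis(enol ether); ring carbons C4–C7 are C1–C4 of the future quinate)
Conditions: tBu2Si(OSO2CF3)2 (1.05 equiv), Et3N (3 equiv), CH2Cl2 (0.02 M), −78 → 0 °C
Reagents that add atoms: di-tert-butylsilyl bis(trifluoromethanesulfonate), CC(C)(C)[Si](OS(=O)(=O)C(F)(F)F)(OS(=O)(=O)C(F)(F)F)C(C)(C)C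
Why: Silyl enol ether formation by soft enolisation: each carbonyl oxygen is silylated and triethylamine removes the only α-protons available (C2–H next to the keto ester, C3–H next to the aldehyde), and because both oxygens end on one silicon atom the seven-membered ring closes with both C=C bonds necessarily Z.

Step 4
Reactants: 5 tert-butyl 2,2-di-tert-butyl-1,3,2-dioxasilepine-4-carboxylate; 6 methyl vinyl ketone (but-3-en-2-one)
Product: 7 tert-butyl 6-acetyl-3,3-di-tert-butyl-2,4-dioxa-3-silabicyclo[3.2.2]non-8-ene-1-carboxylate, acetyl endo (on the side of the C8=C9 bridge, anti to the O–Si–O bridge); in quinate numbering O1 and O4 lie on one face, the ester and the C5 acetyl group on the other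
Conditions: 6 (2 equiv), oxazaborolidinium salt formed from (S)-3,3-diphenyl-1-(2-methylphenyl)tetrahydro-1H,3H-pyrrolo[1,2-c][1,3,2]oxazaborole and HN(SO2CF3)2 (20 mol %), CH2Cl2, −78 → −40 °C; Et3N quench at low temperature
Reagents that add atoms: none
Why: Normal-electron-demand Diels–Alder reaction ([4+2] cycloaddition) of the electron-rich cyclic bis(silyl enol ether) with the enone activated by O-coordination to the cationic boron catalyst; the transition state is asynchronous, C1–C6 bond formation (Mukaiyama–Michael character) running ahead of C4–C5. The closest known reaction type is the oxazaborolidinium-catalysed enantioselective Diels–Alder reaction of silyloxy dienes with α,β-unsaturated ketones. The six-membered carbocycle is closed by suprafacial [4+2] addition across the diene termini C1 and C4, which gives the 2,4-dioxa-3-silabicyclo[3.2.2]nonene. The C1 and C4 centres are held cis by the silylene tether, the C5 centre follows the endo rule (acetyl under the diene π-system and away from the tert-butyl groups on silicon, hence cis to the ester), and the absolute configuration comes from the catalyst, which shields one face of the bound s-trans enone. The step needs regioselectivity (acetyl-bearing carbon at C4, not at C1): the C4 oxygen is through-conjugated with the ester, which makes C1 the nucleophilic terminus and leaves the developing oxocarbenium charge at C4 free of an acceptor, and the unsubstituted enone carbon rather than the substituted one meets the fully substituted C1.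

Step 5
Reactants: 7 (acetyl cycloadduct)
Product: 8 tert-butyl 6-acetoxy-3,3-di-tert-butyl-2,4-dioxa-3-silabicyclo[3.2.2]non-8-ene-1-carboxylate (acetoxy endo, same configuration as 7)
Conditions: Me3SiOOSiMe3 (2 equiv), SnCl4 (15 mol %), trans-cyclohexane-1,2-diamine (15 mol %), 4 Å molecular sieves, CH2Cl2, 0 → 23 °C
Reagents that add atoms: bis(trimethylsilyl) peroxide, C[Si](C)(C)OO[Si](C)(C)C
Why: Baeyer–Villiger oxidation: the secondary ring carbon C5 migrates in preference to methyl with retention of configuration, and the silyl peroxide/Lewis acid couple oxidises ketones without epoxidising the shielded, electron-poor C2=C3 bond.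

Step 6
Reactants: 8 (acetoxy silylene)
Product: 9 tert-butyl (1R,4R,5R)-5-acetoxy-1,4-dihydroxycyclohex-2-ene-1-carboxylate
Conditions: HF·pyridine, THF, 0 → 23 °C
Reagents that add atoms: none
Why: Fluoride-mediated cleavage of both Si–O bonds frees the tertiary C1 and allylic C4 hydroxyls, while the acetate and the tert-butyl ester are untouched under these acidic, non-nucleophilic conditions (desilylation).

Step 7
Reactants: 9 tert-butyl (1R,4R,5R)-5-acetoxy-1,4-dihydroxycyclohex-2-ene-1-carboxylate
Product: 10 tert-butyl (1S,5R)-5-acetoxy-1-hydroxycyclohex-3-ene-1-carboxylate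
Conditions: 2-nitrobenzenesulfonylhydrazide, PPh3, diethyl azodicarboxylate, THF, −30 °C; then 23 °C
Reagents that add atoms: none
Why: Reductive 1,3-transposition of an allylic alcohol: Mitsunobu displacement of the secondary allylic C4–OH by the sulfonylhydrazide (the tertiary C1–OH is inert), loss of arenesulfinic acid to the allylic monoalkyl diazene and retro-ene loss of N2 deliver hydrogen to C2 and move the alkene to C3=C4; the C4 centre is erased, C1 and C5 are untouched.

Step 8
Reactants: 10 tert-butyl (1S,5R)-5-acetoxy-1-hydroxycyclohex-3-ene-1-carboxylate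
Product: 11 tert-butyl 5-O-acetylquinate
Conditions: OsO4 (1.05 equiv), Me2NCH2CH2NMe2 (1.1 equiv), CH2Cl2, −78 °C; then Na2SO3, THF/H2O, 50 °C
Reagents that add atoms: osmium tetroxide, O=[Os](=O)(=O)=O
Why: Directed cis-dihydroxylation by [3+2] addition of OsO4: the diamine-bound oxidant is hydrogen-bonded to the axial homoallylic C1–OH and approaches anti to the allylic C5 acetoxy group, so both new hydroxyls (O3, O4) enter on the face of O1.

Step 9
Reactants: 11 tert-butyl 5-O-acetylquinate
Product: 13 tert-butyl 3,4-O-isopropylidenequinate, via tert-butyl quinate 12 (not isolated)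
Conditions: K2CO3 (0.2 equiv), MeOH, 0 → 23 °C; AcOH to neutralise, concentrate; then acetone, 2,2-dimethoxypropane, TsOH·H2O (cat.), 23 °C
Reagents that add atoms: 2,2-dimethoxypropane, COC(C)(C)OC
Why: Base-catalysed transesterification removes the O5 acetate (so any earlier acetyl migration is irrelevant), then acid-catalysed transketalisation protects the only cis-1,2-diol (O3/O4) as the five-membered isopropylidene acetal, leaving the secondary O5–H and the tertiary O1–H free.

Step 10
Reactants: 14 3,4-bis(methoxymethoxy)benzaldehyde; 15 malonic acid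
Product: 16 (E)-3-[3,4-bis(methoxymethoxy)phenyl]prop-2-enoic acid
Conditions: pyridine, piperidine (cat.), 85 °C
Reagents that add atoms: none
Why: Knoevenagel–Doebner condensation with decarboxylation gives the E-cinnamic acid, and the acetal protecting groups are stable to the basic medium.

Step 11
Reactants: 13 tert-butyl 3,4-O-isopropylidenequinate; 16 (E)-3-[3,4-bis(methoxymethoxy)phenyl]prop-2-enoic acid
Product: 18 tert-butyl 1,5-bis-O-{(E)-3-[3,4-bis(methoxymethoxy)phenyl]prop-2-enoyl}-3,4-O-isopropylidenequinate, via acid chloride 17 (not isolated)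
Conditions: 16 (3 equiv), 1-chloro-N,N,2-trimethylprop-1-en-1-amine (3 equiv), CH2Cl2, 0 → 23 °C; then 13, DMAP (1 equiv), pyridine, ClCH2CH2Cl, 60 °C
Reagents that add atoms: none
Why: Acid chloride formation under neutral conditions (α-chloroenamine) followed by DMAP-catalysed acylation esterifies the secondary O5–H readily and, with excess reagent and heating, the hindered tertiary O1–H; no stereocentre is involved.

Step 12
Reactants: 18 (bis-cinnamoyl acetonide)
Product: 19 tert-butyl 1,5-bis-O-{(E)-3-[3,4-bis(methoxymethoxy)phenyl]prop-2-enoyl}quinate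
Conditions: AcOH/H2O (4:1), 45 °C
Reagents that add atoms: none
Why: Mild acid hydrolysis of the isopropylidene acetal frees the 3,4-diol, whereas the aryl methoxymethyl ethers and the tert-butyl ester need stronger acid (acetal hydrolysis).

Step 13
Reactants: 19 (3,4-diol); 20 succinic anhydride
Product: 21 tert-butyl 1,5-bis-O-{(E)-3-[3,4-bis(methoxymethoxy)phenyl]prop-2-enoyl}-4-O-(3-carboxypropanoyl)quinate
Conditions: Bu2SnO (1.1 equiv), toluene, reflux with azeotropic removal of water; then 20 (1.1 equiv), 23 °C; aqueous citric acid work-up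
Reagents that add atoms: none
Why: Regioselective acylation through the dibutylstannylene acetal of the cis-diol: the equatorial O4 opens the anhydride to give the hydrogen succinate, and the axial O3–H, syn-axial to the C1 acyloxy group, stays free.

Step 14
Reactants: 21 (protected target)
Product: 22 1,5-di-O-caffeoyl-4-O-succinylquinic acid (target)
Conditions: CF3CO2H/CH2Cl2 (1:2), H2O (5 equiv), 0 → 23 °C
Reagents that add atoms: none
Why: Acidolysis: the tert-butyl ester cleaves through the tert-butyl cation and the four aryl methoxymethyl acetals through oxocarbenium ions, while the caffeoyl and succinyl esters and all stereocentres survive, and the absence of base avoids acyl migration.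

**Compound list**

1 | di-tert-butyl oxalate | CC(C)(C)OC(=O)C(=O)OC(C)(C)C | starting material
2 | but-3-en-1-ylmagnesium bromide | C=CCC[Mg]Br | starting material
3 | tert-butyl 2-oxohex-5-enoate | C=CCCC(=O)C(=O)OC(C)(C)C | intermediate
4 | tert-butyl 2,5-dioxopentanoate | O=CCCC(=O)C(=O)OC(C)(C)C | intermediate
5 | tert-butyl 2,2-di-tert-butyl-1,3,2-dioxasilepine-4-carboxylate | CC(C)(C)OC(=O)C1=CC=CO[Si](C(C)(C)C)(C(C)(C)C)O1 | intermediate
6 | methyl vinyl ketone | CC(=O)C=C | starting material
7 | tert-butyl 6-endo-acetyl-3,3-di-tert-butyl-2,4-dioxa-3-silabicyclo[3.2.2]non-8-ene-1-carboxylate | CC(C)(C)[Si]2(C(C)(C)C)O[C@@H]1C=C[C@@](O2)(C(=O)OC(C)(C)C)C[C@H]1C(C)=O | intermediate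
8 | tert-butyl 6-endo-acetoxy-3,3-di-tert-butyl-2,4-dioxa-3-silabicyclo[3.2.2]non-8-ene-1-carboxylate | CC(C)(C)[Si]2(C(C)(C)C)O[C@@H]1C=C[C@@](O2)(C(=O)OC(C)(C)C)C[C@H]1OC(C)=O | intermediate
9 | tert-butyl (1R,4R,5R)-5-acetoxy-1,4-dihydroxycyclohex-2-ene-1-carboxylate | O[C@@H]1C=C[C@@](O)(C(=O)OC(C)(C)C)C[C@H]1OC(C)=O | intermediate
10 | tert-butyl (1S,5R)-5-acetoxy-1-hydroxycyclohex-3-ene-1-carboxylate | CC(C)(C)OC(=O)[C@]1(O)CC=C[C@H](OC(C)=O)C1 | intermediate
11 | tert-butyl 5-O-acetylquinate | O[C@@H]1[C@H](O)C[C@@](O)(C(=O)OC(C)(C)C)C[C@H]1OC(C)=O | intermediate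
12 | tert-butyl quinate | O[C@@H]1[C@H](O)C[C@@](O)(C(=O)OC(C)(C)C)C[C@H]1O | intermediate
13 | tert-butyl 3,4-O-isopropylidenequinate | CC1(C)O[C@@H]2[C@H](O1)C[C@@](O)(C(=O)OC(C)(C)C)C[C@H]2O | intermediate
14 | 3,4-bis(methoxymethoxy)benzaldehyde | COCOc1ccc(C=O)cc1OCOC | starting material
15 | malonic acid | OC(=O)CC(=O)O | starting material
16 | (E)-3-[3,4-bis(methoxymethoxy)phenyl]prop-2-enoic acid | COCOc1ccc(/C=C/C(=O)O)cc1OCOC | intermediate
17 | (E)-3-[3,4-bis(methoxymethoxy)phenyl]prop-2-enoyl chloride | COCOc1ccc(/C=C/C(=O)Cl)cc1OCOC | intermediate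
18 | tert-butyl 1,5-bis-O-{(E)-3-[3,4-bis(methoxymethoxy)phenyl]prop-2-enoyl}-3,4-O-isopropylidenequinate | CC1(C)O[C@@H]2[C@H](O1)C[C@@](OC(=O)/C=C/c1ccc(OCOC)c(OCOC)c1)(C(=O)OC(C)(C)C)C[C@H]2OC(=O)/C=C/c1ccc(OCOC)c(OCOC)c1 | intermediate
19 | tert-butyl 1,5-bis-O-{(E)-3-[3,4-bis(methoxymethoxy)phenyl]prop-2-enoyl}quinate | O[C@@H]1[C@H](O)C[C@@](OC(=O)/C=C/c2ccc(OCOC)c(OCOC)c2)(C(=O)OC(C)(C)C)C[C@H]1OC(=O)/C=C/c1ccc(OCOC)c(OCOC)c1 | intermediate
20 | succinic anhydride | O=C1CCC(=O)O1 | starting material
21 | tert-butyl 1,5-bis-O-{(E)-3-[3,4-bis(methoxymethoxy)phenyl]prop-2-enoyl}-4-O-(3-carboxypropanoyl)quinate | O=C(O)CCC(=O)O[C@@H]1[C@H](O)C[C@@](OC(=O)/C=C/c2ccc(OCOC)c(OCOC)c2)(C(=O)OC(C)(C)C)C[C@H]1OC(=O)/C=C/c1ccc(OCOC)c(OCOC)c1 | intermediate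
22 | 1,5-di-O-caffeoyl-4-O-succinylquinic acid | O=C(O)CCC(=O)O[C@@H]1[C@H](O)C[C@@](OC(=O)/C=C/c2ccc(O)c(O)c2)(C(=O)O)C[C@H]1OC(=O)/C=C/c1ccc(O)c(O)c1 | target

**Step count.** Total: 14 steps. Longest linear sequence: 13 steps (steps 1–9 and 11–14).

**Steps most likely to fail**

Step 4 (key cycloaddition). The strongly acidic catalyst may protodesilylate the diene, the enone β-carbon may bond to C4 instead of C1, or facial discrimination may be poor. The fallback moves control from the catalyst to a chelated, more strongly polarised dienophile carrying an auxiliary. It sets out from 5: reaction with (4S)-4-benzyl-3-(prop-2-enoyl)-1,3-oxazolidin-2-one and Et2AlCl (CH2Cl2, −78 °C) should give the endo imide cycloadduct tert-butyl 6-{[(4S)-4-benzyl-2-oxo-1,3-oxazolidin-3-yl]carbonyl}-3,3-di-tert-butyl-2,4-dioxa-3-silabicyclo[3.2.2]non-8-ene-1-carboxylate F1. Aminolysis with MeNH(OMe)·HCl/AlMe3 should give the N-methoxy-N-methylamide tert-butyl 3,3-di-tert-butyl-6-[methoxy(methyl)carbamoyl]-2,4-dioxa-3-silabicyclo[3.2.2]non-8-ene-1-carboxylate F2, and MeMgBr (THF, −20 °C) then gives the methyl ketone. The fallback comes back to the route at 7.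

Step 3 (cyclic diene). Cyclodehydration of the 1,4-dicarbonyl compound to the furan-2-carboxylate or intermolecular silylation to oligomers may compete with ring closure. The fallback gives up the tether and sets out from 4: TBSOTf/Et3N (CH2Cl2, −78 °C) should give the acyclic diene tert-butyl (2Z,4E)-2,5-bis[(tert-butyldimethylsilyl)oxy]penta-2,4-dienoate F3; the unreactive 4Z isomer would be re-equilibrated with catalytic iodine. Cycloaddition with 6 under the conditions of step 4 should give tert-butyl 5-acetyl-1,4-bis[(tert-butyldimethylsilyl)oxy]cyclohex-2-ene-1-carboxylate F4 (acetyl cis to the ester, O4 trans to O1). Oxidation as in step 5 gives the acetate tert-butyl 5-acetoxy-1,4-bis[(tert-butyldimethylsilyl)oxy]cyclohex-2-ene-1-carboxylate F5, and HF·pyridine gives the diol tert-butyl (1R,4S,5R)-5-acetoxy-1,4-dihydroxycyclohex-2-ene-1-carboxylate F6, the C4 epimer of 9. The conditions of step 7 erase C4, so the fallback comes back to the route at 10.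

Step 11 (double acylation). Acylation of the tertiary O1–H next to the tert-butyl ester may stall at the 5-mono-ester. The fallback builds the cinnamoyl groups on the oxygen atoms instead of transferring them, and sets out from 13: heating with 2,2-dimethyl-1,3-dioxane-4,6-dione (toluene, 90 °C), which also acylates tertiary alcohols, should give the bis(hydrogen malonate) tert-butyl 1,5-bis-O-(carboxyacetyl)-3,4-O-isopropylidenequinate F7. Knoevenagel–Doebner condensation with 14 (pyridine, piperidine cat., 50 °C) then forms both E-cinnamates with decarboxylation. The fallback comes back to the route at 18.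

**Further compounds**

F1 | step 4 | tert-butyl 6-endo-{[(4S)-4-benzyl-2-oxo-1,3-oxazolidin-3-yl]carbonyl}-3,3-di-tert-butyl-2,4-dioxa-3-silabicyclo[3.2.2]non-8-ene-1-carboxylate | CC(C)(C)[Si]2(C(C)(C)C)O[C@@H]1C=C[C@@](O2)(C(=O)OC(C)(C)C)C[C@H]1C(=O)N1C(=O)OC[C@@H]1Cc1ccccc1
F2 | step 4 | tert-butyl 3,3-di-tert-butyl-6-endo-[methoxy(methyl)carbamoyl]-2,4-dioxa-3-silabicyclo[3.2.2]non-8-ene-1-carboxylate | CC(C)(C)[Si]2(C(C)(C)C)O[C@@H]1C=C[C@@](O2)(C(=O)OC(C)(C)C)C[C@H]1C(=O)N(C)OC
F3 | step 3 | tert-butyl (2Z,4E)-2,5-bis[(tert-butyldimethylsilyl)oxy]penta-2,4-dienoate | CC(C)(C)OC(=O)/C(O[Si](C)(C)C(C)(C)C)=C/C=C/O[Si](C)(C)C(C)(C)C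
F4 | step 3 | tert-butyl 5-acetyl-1,4-bis[(tert-butyldimethylsilyl)oxy]cyclohex-2-ene-1-carboxylate (acetyl and O4 cis to the ester) | CC(C)(C)[Si](C)(C)O[C@H]1C=C[C@@](O[Si](C)(C)C(C)(C)C)(C(=O)OC(C)(C)C)C[C@H]1C(C)=O
F5 | step 3 | tert-butyl 5-acetoxy-1,4-bis[(tert-butyldimethylsilyl)oxy]cyclohex-2-ene-1-carboxylate | CC(C)(C)[Si](C)(C)O[C@H]1C=C[C@@](O[Si](C)(C)C(C)(C)C)(C(=O)OC(C)(C)C)C[C@H]1OC(C)=O
F6 | step 3 | tert-butyl (1R,4S,5R)-5-acetoxy-1,4-dihydroxycyclohex-2-ene-1-carboxylate | O[C@H]1C=C[C@@](O)(C(=O)OC(C)(C)C)C[C@H]1OC(C)=O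
F7 | step 11 | tert-butyl 1,5-bis-O-(carboxyacetyl)-3,4-O-isopropylidenequinate | CC1(C)O[C@@H]2[C@H](O1)C[C@@](OC(=O)CC(=O)O)(C(=O)OC(C)(C)C)C[C@H]2OC(=O)CC(=O)O
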